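All runs are simulated on assumed constants; noise was put on by code.

The flask holds X at 0.600 M, and this molar charge c, not the equivalents, is the setting to follow. Eta and zeta differ in equivalents (6 equiv against 3 equiv) but share c = 1.20 M 1.20 M, and at 0.417 d they read E 5.9% and 5.6%.

| flask | G | J | X | remark | time |
|---|---|---|---|---|---|
| alpha | 0.20 M | 0.20 M | 1.5 equiv | run made earlier |  |
| eta | 0.20 M | 0.20 M | 6 equiv | run made earlier |  |
| zeta | 0.40 M | 0.40 M | 3 equiv | run made earlier |  |
| flask | 0.20 M | 0.20 M | 3.00 equiv |  | 4.0 d |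

| run | time / d | E / % | Z / % | G / % |
|---|---|---|---|---|
| alpha | 0.417 | 8.0 | 14.4 | 32.1 |
| alpha | 0.625 | 10.5 | 17.5 | 27.4 |
| alpha | 0.833 | 12.1 | 21.3 | 23.7 |
| alpha | 1.25 | 14.1 | 24.3 | 19.8 |
| alpha | 2.00 | 15.2 | 28.0 | 16.3 |
| alpha | 3.00 | 16.0 | 30.7 | 14.8 |
| eta | 0.417 | 5.9 | 33.8 | 13.9 |
| eta | 0.625 | 7.2 | 38.0 | 9.1 |
| eta | 0.833 | 7.3 | 40.4 | 6.7 |
| eta | 1.25 | 7.7 | 43.8 | 4.2 |
| eta | 2.00 | 7.3 | 45.8 | 3.8 |
| eta | 3.00 | 5.7 | 47.8 | 3.1 |
| zeta | 0.417 | 5.6 | 32.2 | 15.6 |
| zeta | 0.625 | 7.2 | 36.1 | 11.5 |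
| zeta | 1.25 | 8.7 | 41.1 | 6.5 |
| zeta | 2.08 | 7.8 | 43.6 | 5.5 |
| zeta | 3.00 | 7.7 | 45.6 | 4.2 |

(scatter of a reading: 0.3 percentage points)

- X is single-handed; G and J are mirror images of each other, charged as a racemate, each of them at the stated concentration
- the numbers in the tables scatter with a standard deviation of 0.3 percentage points
- the handed part of X does not stay in what it makes, so the products of the two hands are mirror images too

- the best time, 4.0 d at the latest, for E
- the amount of E, in percent of the G and J together charged, at that time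
- earliest time at which at least nineteen twentieths of that best amount are there, in d
- latest time at which they still are, in d

E, an intermediate, rises and falls like a middle tank. Its top reading is 16.0% in alpha, at c = 0.300 M, and 7.7% in eta: a factor 2.08 for a factor 4.00 in c. So the top of E goes roughly as one over the square root of c. That gives a reduced top P, the top of E multiplied by the root of c over eta's c.

A first link takes P from eta and zeta, 8.20%, which puts the flask at 11.6%. That link is weak: zeta tops 1 percentage point above eta, more than the scatter, and it holds twice the flask's G. Alpha and eta share the flask's G, though alpha's top is one reading, its last, with the scatter of a single reading. From those two, P = 7.85%, and the flask's top is 11.1%. The same root on eta's top time, 1.25 d, gives 1.77 d.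

The forecast gives 11.3% at 2.2 d, open from 1.05 d to 3.7 d, on “a broad maximum near 2.2 d”, a later top than the one reckoned here.

The flask gives 11.2% at 1.63 d, and the asked share of that best amount stands from 1.06 d to 2.48 d.

    X + J → L (k = 0.00102 L mol⁻¹ min⁻¹)
    X + G → Z (k = 0.00252 L mol⁻¹ min⁻¹)
    2 X → Q (k = 5.24 × 10⁻⁴ L mol⁻¹ min⁻¹)
    J ⇌ E (K = 0.760, k = 1.83 × 10⁻⁴ min⁻¹)
    G ⇌ E (K = 0.760, k = 1.83 × 10⁻⁴ min⁻¹)

The flask's top stands 0.10 points above the reckoned 11.1%, and it comes earlier than the reckoned 1.77 d. The neighbour with 7.50 equiv of X, all else as in the flask, has c = 1.50 M, so P puts its top at 7.02%. That neighbour's top of E is 6.82%.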